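## Retrosynthetic overview

1. The strategy rests on ring C, the maleimide N1–C2(=O)–C3=C4–C5(=O). Its C3=C4 bond carries the chroman-7-ylmethyl group and the 4-hydroxyphenyl ring D and sits between two carbonyl carbons. C3=C4 is therefore read as an internal alkyne, C5=O as carbon monoxide and C2(=O)–N1 as an isocyanate.
2. N–H imide ⇒ maleic anhydride ⇒ N-(4-methoxybenzyl) imide ⇒ [2+2+1] union of a bis-silylated 1,3-diarylpropyne, CO and 4-methoxybenzyl isocyanate.
3. 1,3-Diarylpropyne ⇒ sp–sp3 coupling of a chroman-7-ylmethyl bromide with the magnesium acetylide of silylated 4-ethynylphenol, which is made from 4-iodophenol.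
4. Chromanylmethyl bromide ⇒ (S)-chroman-3-ol ⇒ benzylic hydride opening of a (3S,4S)-epoxychroman ⇒ Jacobsen–Katsuki epoxidation of a 2,2-dimethylchromene ⇒ prenylation and oxidative cyclisation of methyl 4-bromo-3-hydroxybenzoate.
5. Ring order: rings A (chroman benzene ring) and D are bought. Ring B (pyran) closes in step 2. Ring C closes in step 11 and is re-closed through O in step 12 and through NH in step 13.

Key step: step 11

Remark on the chemistry: the only stereocentre, chroman C3, reads as S in the given SMILES. It is set on the closed chromene and not on an open epoxyprenylphenol, because the latter can close either 6-endo (chromanol) or 5-exo (dihydrobenzofuran).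

## Route

Step 1
Reactants: 1 methyl 4-bromo-3-hydroxybenzoate; 2 prenylboronic acid pinacol ester
Product: 3 methyl 3-hydroxy-4-(3-methylbut-2-en-1-yl)benzoate
Conditions: Pd(PPh3)4 (5 mol %), CsF (4 equiv), THF, 65 °C
Reagents that add atoms: none
Why: Suzuki–Miyaura allyl–aryl coupling in which the bromine fixes the site on ring A, the para ester speeds oxidative addition, and the prenylpalladium species should equilibrate to its primary σ-allyl form before reductive elimination, so the linear prenyl arene is expected rather than the 1,1-dimethylallyl isomer.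

Step 2
Reactants: 3 methyl 3-hydroxy-4-(3-methylbut-2-en-1-yl)benzoate
Product: 5 methyl 2,2-dimethyl-2H-chromene-7-carboxylate, via o-quinone methide 4 (not isolated)
Conditions: DDQ (1.2 equiv), toluene, 110 °C
Reagents that add atoms: none
Why: Dehydrogenative cyclisation of an o-prenylphenol, known for ester-bearing prenylphenols, in which DDQ takes hydride from the benzylic and allylic CH2 together with the phenol proton, and the (Z)-vinyl o-quinone methide 4 closes ring B by oxa-6π electrocyclisation onto the dimethyl-substituted terminus.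

Step 3
Reactants: 5 methyl 2,2-dimethyl-2H-chromene-7-carboxylate
Product: 6 methyl (3S,4S)-3,4-epoxy-2,2-dimethylchroman-7-carboxylate
Conditions: (S,S)-[N,N'-bis(3,5-di-tert-butylsalicylidene)cyclohexane-1,2-diaminato]MnCl (4 mol %), 4-phenylpyridine N-oxide (20 mol %), aq. NaOCl (Na2HPO4 buffer, pH 11.3), CH2Cl2, 0 °C
Reagents that add atoms: sodium hypochlorite, [Na+].[O-]Cl
Why: Jacobsen–Katsuki epoxidation of a conjugated cis-olefin of the 2,2-dimethylchromene class, the best substrate type for this catalyst, in which side-on approach to the oxo-manganese species of the (S,S)-ligand delivers oxygen to the face that gives the (3S,4S)-oxirane and so sets C3.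

Step 4
Reactants: 6 methyl (3S,4S)-3,4-epoxy-2,2-dimethylchroman-7-carboxylate
Product: 7 (S)-7-(hydroxymethyl)-2,2-dimethylchroman-3-ol
Conditions: LiAlH4 (3 equiv), THF, 0 °C to 40 °C; then H2O, 15% aq. NaOH
Reagents that add atoms: none
Why: Hydride reduction in which SN2 attack falls on benzylic C4, the site that nucleophiles attack in 3,4-epoxychromans because C3 is shielded by quaternary C2, so the C3–O bond and its S configuration stay untouched while the ester is reduced to the primary alcohol in the same operation.

Step 5
Reactants: 7 (S)-7-(hydroxymethyl)-2,2-dimethylchroman-3-ol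
Product: 8 (S)-7-(bromomethyl)-2,2-dimethylchroman-3-ol
Conditions: CBr4 (1.05 equiv), PPh3 (1.1 equiv), CH2Cl2, 0 °C
Reagents that add atoms: carbon tetrabromide, BrC(Br)(Br)Br
Why: Appel reaction with one equivalent of reagent, in which the unhindered primary benzylic hydroxyl is activated and displaced far faster than the secondary, neopentyl-type C3 hydroxyl.

Step 6
Reactants: 8 (S)-7-(bromomethyl)-2,2-dimethylchroman-3-ol
Product: 9 (S)-7-(bromomethyl)-3-(tert-butyldimethylsilyloxy)-2,2-dimethylchroman
Conditions: TBSOTf (1.2 equiv), 2,6-lutidine (1.5 equiv), CH2Cl2, 0 °C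
Reagents that add atoms: tert-butyldimethylsilyl triflate, CC(C)(C)[Si](C)(C)OS(=O)(=O)C(F)(F)F
Why: Silyl ether formation with the triflate, which is reactive enough for the hindered C3 hydroxyl, while the hindered base does not quaternise with the benzylic bromide at this temperature.

Step 7
Reactants: 10 4-iodophenol
Product: 11 tert-butyl(4-iodophenoxy)dimethylsilane
Conditions: TBSCl (1.1 equiv), imidazole (2 equiv), CH2Cl2, rt
Reagents that add atoms: tert-butyldimethylsilyl chloride, CC(C)(C)[Si](C)(C)Cl
Why: Standard imidazole-promoted silylation of a phenol, which masks the acidic OH for the organometallic steps and for the isocyanate.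

Step 8
Reactants: 11 tert-butyl(4-iodophenoxy)dimethylsilane; 12 trimethylsilylacetylene
Product: 13 tert-butyldimethyl{4-[(trimethylsilyl)ethynyl]phenoxy}silane
Conditions: PdCl2(PPh3)2 (2 mol %), CuI (4 mol %), Et3N, THF, rt
Reagents that add atoms: none
Why: Sonogashira coupling of an aryl iodide, which proceeds at room temperature and leaves both silyl groups intact.

Step 9
Reactants: 13 tert-butyldimethyl{4-[(trimethylsilyl)ethynyl]phenoxy}silane
Product: 14 tert-butyl(4-ethynylphenoxy)dimethylsilane
Conditions: K2CO3 (0.2 equiv), MeOH/CH2Cl2 1:1, 0 °C, short contact time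
Reagents that add atoms: none
Why: Methanolysis (protodesilylation) of the C(sp)–SiMe3 bond, which is much faster than attack on the bulkier aryl tert-butyldimethylsilyl ether when base is catalytic and the mixture is kept cold.

Step 10
Reactants: 14 tert-butyl(4-ethynylphenoxy)dimethylsilane; 9 (S)-7-(bromomethyl)-3-(tert-butyldimethylsilyloxy)-2,2-dimethylchroman
Product: 16 (S)-bis-TBS 1-(4-hydroxyphenyl)-3-(3-hydroxy-2,2-dimethylchroman-7-yl)propyne, via alkynylmagnesium bromide 15 (not isolated)
Conditions: 14 (1.3 equiv), EtMgBr (1.25 equiv), THF, 0 to 40 °C; then CuBr·SMe2 (10 mol %), 9, THF, 60 °C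
Reagents that add atoms: none
Why: Copper-catalysed alkylation of a magnesium acetylide with a benzylic bromide, the classical route to 1,3-diarylpropynes, chosen because it needs no carbonate or amine base that could strip the aryl silyl ether or shift the new ArCH2–C≡C unit to the allene.

Step 11
Reactants: 16 (S)-bis-TBS 1-(4-hydroxyphenyl)-3-(3-hydroxy-2,2-dimethylchroman-7-yl)propyne; 17 4-methoxybenzyl isocyanate
Product: 18 N-(4-methoxybenzyl) bis-TBS asperimide C
Conditions: Ru3(CO)12 (5 mol %), CO (1 atm), 17 (1.5 equiv, freshly distilled), dry mesitylene, 130 °C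
Reagents that add atoms: carbon monoxide, [C-]#[O+]
Why: This is the ruthenium-catalysed carbonylative [2+2+1] cocyclisation of an internal alkyne, an isocyanate and CO, a known entry to tetrasubstituted maleimides, applied here to an aryl/benzyl alkyne and a benzylic isocyanate. A zerovalent ruthenium carbonyl fragment couples the C≡C bond of 16 oxidatively with the C=N bond of 17 to a five-membered azaruthenacycle (C2–C3 formed), CO then inserts (C4–C5 formed), and reductive elimination makes C5–N1 and returns zerovalent ruthenium. Ring C is thus closed by an intermolecular three-component annulation whose ring-forming event is C–N reductive elimination from a six-membered ruthenacycle. No stereocentre is created, and the S centre at chroman C3 bears neither an acidic hydrogen nor a leaving group under these neutral conditions, so it passes through unchanged. Regiocontrol is not required, since whichever way round the isocyanate adds to the unsymmetrical alkyne, C2 and C5 end as the two carbonyl positions flanking N1 and the same constitution results. The step needs chemoselectivity only: both hydroxyls are silylated so that 17 is not lost as carbamate, the absence of base and amine keeps the doubly activated ArCH2–C≡C hydrogens from shifting to the allene, and the CO atmosphere with excess isocyanate disfavours alkyne trimerisation and 2:1 pyridone formation.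

Step 12
Reactants: 18 N-(4-methoxybenzyl) bis-TBS asperimide C
Product: 20 (S)-3-{[3-(tert-butyldimethylsilyloxy)-2,2-dimethylchroman-7-yl]methyl}-4-(4-hydroxyphenyl)furan-2,5-dione, via ring-opened maleic diacid 19 (not isolated)
Conditions: 5 M aq. KOH, EtOH, 80 °C, degassed, argon; then 2 M HCl to pH 1, 0 °C to rt
Reagents that add atoms: potassium hydroxide, [K+].[OH-]
Why: Alkaline imide hydrolysis followed by acid-induced cyclodehydration, in which hydroxide frees 4-methoxybenzylamine and also cleaves the phenolic silyl ether, and the tetrasubstituted (Z)-diacid 19, with its carboxyl groups held cis, closes spontaneously to the anhydride on acidification while the hindered alkyl silyl ether should persist.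

Step 13
Reactants: 20 (S)-3-{[3-(tert-butyldimethylsilyloxy)-2,2-dimethylchroman-7-yl]methyl}-4-(4-hydroxyphenyl)furan-2,5-dione
Product: 21 (S)-3-O-TBS asperimide C
Conditions: (Me3Si)2NH (10 equiv), MeOH (5 equiv), DMF, rt; aqueous work-up
Reagents that add atoms: hexamethyldisilazane, C[Si](C)(C)N[Si](C)(C)C
Why: Anhydride-to-imide exchange by ammonia released slowly from hexamethyldisilazane and methanol, a room-temperature aminolysis–cyclodehydration that spares the C3 silyl ether and the benzylic CH2 the hot acetic acid of the ammonium acetate variant.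

Step 14
Reactants: 21 (S)-3-O-TBS asperimide C
Product: 22 asperimide C
Conditions: HF·pyridine, THF, 0 °C to rt
Reagents that add atoms: none
Why: Fluoride-mediated desilylation under mildly acidic conditions, which avoids deprotonating the imide and the ring C benzylic position and does not touch the C3–O bond, so the S configuration is retained.

## Compound list

1 | methyl 4-bromo-3-hydroxybenzoate | COC(=O)c1ccc(Br)c(O)c1 | starting material
2 | prenylboronic acid pinacol ester, 4,4,5,5-tetramethyl-2-(3-methylbut-2-en-1-yl)-1,3,2-dioxaborolane | CC(C)=CCB1OC(C)(C)C(C)(C)O1 | starting material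
3 | methyl 3-hydroxy-4-(3-methylbut-2-en-1-yl)benzoate | COC(=O)c1ccc(CC=C(C)C)c(O)c1 | intermediate
4 | o-quinone methide, methyl (Z)-4-(3-methylbut-2-en-1-ylidene)-3-oxocyclohexa-1,5-diene-1-carboxylate | O=C1C=C(C(=O)OC)C=C/C1=C/C=C(C)C | intermediate
5 | methyl 2,2-dimethyl-2H-chromene-7-carboxylate | CC1(C)Oc2cc(C(=O)OC)ccc2C=C1 | intermediate
6 | methyl (3S,4S)-3,4-epoxy-2,2-dimethylchroman-7-carboxylate (cis-fused oxirane on C3–C4) | CC1(C)Oc2cc(C(=O)OC)ccc2[C@@H]3O[C@@H]31 | intermediate
7 | (S)-7-(hydroxymethyl)-2,2-dimethylchroman-3-ol | CC1(C)Oc2cc(CO)ccc2C[C@@H]1O | intermediate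
8 | (S)-7-(bromomethyl)-2,2-dimethylchroman-3-ol | CC1(C)Oc2cc(CBr)ccc2C[C@@H]1O | intermediate
9 | (S)-7-(bromomethyl)-3-(tert-butyldimethylsilyloxy)-2,2-dimethylchroman | CC1(C)Oc2cc(CBr)ccc2C[C@@H]1O[Si](C)(C)C(C)(C)C | intermediate
10 | 4-iodophenol | Oc1ccc(I)cc1 | starting material
11 | tert-butyl(4-iodophenoxy)dimethylsilane | CC(C)(C)[Si](C)(C)Oc1ccc(I)cc1 | intermediate
12 | trimethylsilylacetylene | C#C[Si](C)(C)C | starting material
13 | tert-butyldimethyl{4-[(trimethylsilyl)ethynyl]phenoxy}silane | CC(C)(C)[Si](C)(C)Oc1ccc(C#C[Si](C)(C)C)cc1 | intermediate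
14 | tert-butyl(4-ethynylphenoxy)dimethylsilane | CC(C)(C)[Si](C)(C)Oc1ccc(C#C)cc1 | intermediate
15 | {4-[(tert-butyldimethylsilyl)oxy]phenyl}ethynylmagnesium bromide | CC(C)(C)[Si](C)(C)Oc1ccc(C#C[Mg]Br)cc1 | intermediate
16 | (S)-bis-TBS 1-(4-hydroxyphenyl)-3-(3-hydroxy-2,2-dimethylchroman-7-yl)propyne | CC1(C)Oc2cc(CC#Cc3ccc(O[Si](C)(C)C(C)(C)C)cc3)ccc2C[C@@H]1O[Si](C)(C)C(C)(C)C | intermediate
17 | 4-methoxybenzyl isocyanate | COc1ccc(CN=C=O)cc1 | starting material
18 | N-(4-methoxybenzyl) bis-TBS asperimide C, (S)-configured at chroman C3 | CC1(C)Oc2cc(CC3=C(c4ccc(O[Si](C)(C)C(C)(C)C)cc4)C(=O)N(Cc4ccc(OC)cc4)C3=O)ccc2C[C@@H]1O[Si](C)(C)C(C)(C)C | intermediate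
19 | (Z)-2-{[(S)-3-(tert-butyldimethylsilyloxy)-2,2-dimethylchroman-7-yl]methyl}-3-(4-hydroxyphenyl)butenedioic acid (present as its potassium salt) | CC1(C)Oc2cc(C/C(C(=O)O)=C(/C(=O)O)c3ccc(O)cc3)ccc2C[C@@H]1O[Si](C)(C)C(C)(C)C | intermediate
20 | (S)-3-{[3-(tert-butyldimethylsilyloxy)-2,2-dimethylchroman-7-yl]methyl}-4-(4-hydroxyphenyl)furan-2,5-dione | CC1(C)Oc2cc(CC3=C(c4ccc(O)cc4)C(=O)OC3=O)ccc2C[C@@H]1O[Si](C)(C)C(C)(C)C | intermediate
21 | (S)-3-O-TBS asperimide C | CC1(C)Oc2cc(CC3=C(c4ccc(O)cc4)C(=O)NC3=O)ccc2C[C@@H]1O[Si](C)(C)C(C)(C)C | intermediate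
22 | asperimide C, (S) | CC1(C)Oc2cc(CC3=C(c4ccc(O)cc4)C(=O)NC3=O)ccc2C[C@@H]1O | target

## Step count and risks

Total step count: 14. Longest linear sequence: 11 steps (steps 1–6 and 10–14, from 1).

**Step 11.** At 130 °C the propargylic and benzylic CH2 may undergo a 1,3-hydrogen shift to the allene before the alkyne is captured, promoted by a ruthenium hydride or by traces of amine. Isocyanate trimerisation or 2:1 alkyne–isocyanate pyridone formation may also outrun CO insertion.

The fallback buys ring C instead of building it. It sets out from 9 and comes back to the route at 20.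
- Commercial 1-benzyl-3,4-dibromopyrrole-2,5-dione is mono-arylated with one equivalent of commercial 4-(tert-butyldimethylsilyloxy)phenylboronic acid. This Suzuki–Miyaura coupling (Pd(PPh3)4, K3PO4, 1,4-dioxane, 60 °C) gives 1-benzyl-3-bromo-4-[4-(tert-butyldimethylsilyloxy)phenyl]pyrrole-2,5-dione F1.
- Bromide 9 is treated with Zn dust and LiCl in THF to give {(S)-3-(tert-butyldimethylsilyloxy)-2,2-dimethylchroman-7-yl}methylzinc bromide F2.
- Negishi coupling of the two (Pd(PPh3)4, THF, rt to 50 °C) gives N-benzyl bis-TBS asperimide C F3.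
- F3 is hydrolysed under the conditions of step 12, through 19, to anhydride 20.

**Step 12.** In hot alkali the ring C double bond may migrate towards the benzylic carbon, the benzylic CH2 may autoxidise, and cleavage of the second acyl–nitrogen bond may stall.

The fallback removes the N-substituent oxidatively without base. It sets out from 18 and comes back at 22.
- (NH4)2Ce(NO3)6 (3–4 equiv, MeCN/H2O, 0 °C) oxidises the 4-methoxybenzyl group, whose CH2 lies para to its methoxy group, while the phenol of ring D is still masked. This gives bis-TBS asperimide C F4.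
- HF·pyridine in THF then removes both silyl groups to give 22.

**Step 2.** Hydride abstraction may be slow, because the ester para to the CH2 destabilises the developing cation. Long heating with DDQ may consume the phenol through quinone adducts.

The fallback sets the stereocentre on the open chain and closes ring B by epoxide opening. It sets out from 3 and comes back at 7.
- TBSCl and imidazole give methyl 3-(tert-butyldimethylsilyloxy)-4-(3-methylbut-2-en-1-yl)benzoate F5.
- Shi epoxidation follows with 1,2:4,5-di-O-isopropylidene-β-L-erythro-2,3-hexodiulo-2,6-pyranose, the mirror image of the D-fructose-derived ketone that gives R epoxides from this olefin class. With KHSO5 (as 2KHSO5·KHSO4·K2SO4) and K2CO3 buffer in MeCN/dimethoxymethane/H2O at 0 °C it gives methyl 3-(tert-butyldimethylsilyloxy)-4-{[(S)-3,3-dimethyloxiran-2-yl]methyl}benzoate F6.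
- Bu4NF buffered with AcOH frees the phenol without building up phenoxide, which would close 5-exo at the stereocentre. The product is methyl 4-{[(S)-3,3-dimethyloxiran-2-yl]methyl}-3-hydroxybenzoate F7.
- Camphorsulfonic acid (10 mol %, CH2Cl2, 0 °C) directs the phenol to the tertiary epoxide carbon (6-endo, C3–O bond untouched). This gives methyl (S)-3-hydroxy-2,2-dimethylchroman-7-carboxylate F8.
- LiAlH4 in THF reduces F8 to 7.

## Further compounds

F1 | step 11 | 1-benzyl-3-bromo-4-[4-(tert-butyldimethylsilyloxy)phenyl]pyrrole-2,5-dione | O=C1N(Cc2ccccc2)C(=O)C(c2ccc(O[Si](C)(C)C(C)(C)C)cc2)=C1Br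
F2 | step 11 | {(S)-3-(tert-butyldimethylsilyloxy)-2,2-dimethylchroman-7-yl}methylzinc bromide | CC1(C)Oc2cc(C[Zn]Br)ccc2C[C@@H]1O[Si](C)(C)C(C)(C)C
F3 | step 11 | N-benzyl bis-TBS asperimide C | CC1(C)Oc2cc(CC3=C(c4ccc(O[Si](C)(C)C(C)(C)C)cc4)C(=O)N(Cc4ccccc4)C3=O)ccc2C[C@@H]1O[Si](C)(C)C(C)(C)C
F4 | step 12 | bis-TBS asperimide C | CC1(C)Oc2cc(CC3=C(c4ccc(O[Si](C)(C)C(C)(C)C)cc4)C(=O)NC3=O)ccc2C[C@@H]1O[Si](C)(C)C(C)(C)C
F5 | step 2 | methyl 3-(tert-butyldimethylsilyloxy)-4-(3-methylbut-2-en-1-yl)benzoate | COC(=O)c1ccc(CC=C(C)C)c(O[Si](C)(C)C(C)(C)C)c1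
F6 | step 2 | methyl 3-(tert-butyldimethylsilyloxy)-4-{[(S)-3,3-dimethyloxiran-2-yl]methyl}benzoate | COC(=O)c1ccc(C[C@@H]2OC2(C)C)c(O[Si](C)(C)C(C)(C)C)c1
F7 | step 2 | methyl 4-{[(S)-3,3-dimethyloxiran-2-yl]methyl}-3-hydroxybenzoate | COC(=O)c1ccc(C[C@@H]2OC2(C)C)c(O)c1
F8 | step 2 | methyl (S)-3-hydroxy-2,2-dimethylchroman-7-carboxylate | CC1(C)Oc2cc(C(=O)OC)ccc2C[C@@H]1O
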